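**The leftover.** Tuesday's flask ends with 67.2% of its J unreacted and Saturday's with 29.2%, and neither J is still falling. So I run these flasks in slow motion.

common to all: J 0.40 M
- Tuesday's: Z 0.18 M; run made earlier
- Saturday's: Z 0.81 M; run made earlier
- summer: Z 1.20 M; time 1.5 h
- autumn: Z 0.200 M; time 1.5 h

| run | time / min | E / % | G / % | J / % |
|---|---|---|---|---|
| Tuesday's | 15.0 | 19.8 | 1.1 | 75.6 |
| Tuesday's | 30.0 | 22.4 | 1.1 | 69.5 |
| Tuesday's | 50.0 | 20.4 | 1.0 | 68.0 |
| Tuesday's | 60.0 | 18.8 | 1.0 | 67.9 |
| Tuesday's | 80.0 | 15.4 | 1.3 | 67.5 |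
| Tuesday's | 90.0 | 14.2 | 1.4 | 67.2 |
| Saturday's | 8.00 | 37.3 | 5.5 | 49.3 |
| Saturday's | 12.0 | 38.7 | 8.5 | 43.4 |
| Saturday's | 20.0 | 38.9 | 12.6 | 36.2 |
| Saturday's | 30.0 | 36.6 | 13.7 | 32.8 |
| Saturday's | 50.0 | 30.8 | 17.1 | 28.9 |
| Saturday's | 90.0 | 21.7 | 17.4 | 29.2 |

(each reading ± 0.5 percentage points)



1. which of these holds the largest part of the J at the end of summer (E / X / G / J)
2. which of these holds the largest part of the J at the end of autumn (E / X / G / J)
3. final E in autumn, as a percentage of the J charged

**First minutes.** J turns into E quickly: Tuesday's E reads 19.8% after 15.0 min.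

**The middle.** E tops out, as a reading, near 22.4% on Tuesday and 38.9% on Saturday. By 50.0 min Tuesday's J has nearly stopped: it moves from 68.0% to 67.2% by the last reading.

**The end.** J stands still but E keeps falling, so I freeze one number, 0.00876 min⁻¹ from Saturday's last two readings: the late decay constant of E, the drop of ln E per minute once J stands still. Tuesday's last readings give 0.00935 min⁻¹, with a quarter of Saturday's Z charge. That makes a half-life of 79.1 min.

**My reckoning.** Autumn is Tuesday with slightly more Z. I scale Tuesday's E at 50.0 min by the Z charges and let the constant run to the end, which gives E 16.0%. I expect J to stay the largest part, as on Tuesday. For summer I reckon nothing.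

**The forecast.** It names X for summer, J for autumn and E 15%, a little lower than my figure. Of the late fall it says: "a slow Z-independent E→X path exists".

**The flask.** For summer the flask gives G, which holds 27.0%, more than J, E or X; X holds 7.58%, and a further product, D, holds 24.1%. Autumn ends with J at 65.0% and E 15.2%.

    J + Z → E (k = 0.00332 M⁻¹ s⁻¹)
    Z + E → X (k = 0.00227 M⁻¹ s⁻¹)
    Z + X → G (k = 0.0105 M⁻¹ s⁻¹)
    2 Z → L (k = 0.00147 M⁻¹ s⁻¹)
    E → D (k = 1.46 × 10⁻⁴ s⁻¹)

**The turn.** In autumn at 0.113 h, E is made 4.63 times faster than it is used up. At 1.50 h its making is hardly any of its use, with Z, the limiting reagent, at 0.106% of its charge. From the 21.8% of E at 0.750 h, the constant gives 14.7% at the end.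

**The neighbour.** With 0.10 M of J, the late decay constant by itself multiplies E by 45.5% over the whole time. The computed flask holds E 25.3% and D 22.1% with 8.6% of its Z left, so that factor counts the late decay and not what the remaining Z takes from E.

(The earlier runs and the new flask stem from a simulated flask for an exercise, and the scatter is random.)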